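**Retrosynthetic overview**
1. The only strategic disconnections are the two galloyl ester C–O bonds (O3–acyl and O5–acyl); both are made in one operation on a phenol-silylated (−)-epicatechin.
2. The O5 ester comes from a site-selective silyl-to-aroyl exchange at O5 (new). The O3 ester comes from ordinary O-acylation of the only free hydroxyl. The 7-, 3'- and 4'-oxygens stay silylated.
3. The aroyl donor is persilylated gallic acid, so one fluoride step frees all nine phenols at the end.
4. No ring is formed: rings A, C and B and both stereocentres (2R,3R) come intact from (−)-epicatechin, and the galloyl rings from gallic acid.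

Assumption: (−)-epicatechin and gallic acid are bought as bulk natural-product chemicals; the target SMILES was checked to be (2R,3R), the configuration of (−)-epicatechin. (TBS = tert-butyldimethylsilyl; TBSO = tert-butyldimethylsilyloxy.)

**Step 1**
Reactants: 1 gallic acid (3,4,5-trihydroxybenzoic acid)
Product: 3 3,4,5-tris(tert-butyldimethylsilyloxy)benzoic acid, via persilylated silyl ester 2 (not isolated)
Conditions: TBSCl (4.5 equiv), imidazole, DMF, rt; then AcOH/THF/H2O (3:1:1), rt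
Reagents that add atoms: tert-butyldimethylsilyl chloride (TBSCl), CC(C)(C)[Si](C)(C)Cl
Why: Imidazole-promoted silylation (Corey conditions) caps the three phenols and the acid, and mild aqueous acid then hydrolyses only the labile silyl ester because aryl silyl ethers are stable to it; no stereocentre is involved.

**Step 2**
Reactants: 4 (−)-epicatechin, (2R,3R)-2-(3,4-dihydroxyphenyl)chromane-3,5,7-triol
Product: 5 5,7,3',4'-tetra-O-TBS-(−)-epicatechin (2R,3R; 3-OH free)
Conditions: TBSCl (4.3 equiv), imidazole, DMF, 0 °C → rt, Ar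
Reagents that add atoms: tert-butyldimethylsilyl chloride (TBSCl), CC(C)(C)[Si](C)(C)Cl
Why: Chemoselective silylation: the four phenols react far faster with TBSCl/imidazole than the hindered axial secondary 3-OH, so a small excess stops at the tetra-aryl ether, and C2 and C3 are untouched under these mild, non-epimerising conditions.

**Step 3**
Reactants: 3 3,4,5-tris(TBSO)benzoic acid (2.6 equiv); 5 5,7,3',4'-tetra-O-TBS-(−)-epicatechin
Product: 9 7,3',4'-tri-O-TBS-(−)-epicatechin 3,5-bis-O-[3,4,5-tris(TBSO)benzoate] (2R,3R), via aroyl trifluoroacetate 6 (not isolated), via 3-O-monoester 7 (not isolated), via 5-hydroxy 3-O-monoester 8 (not isolated)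
Conditions: 3, (CF3CO)2O (2.4 equiv), CH2Cl2, 0 °C; then 5, 0 °C; then CF3CO2H (15 vol%), 0 °C → rt
Reagents that add atoms: trifluoroacetic anhydride, O=C(OC(=O)C(F)(F)F)C(F)(F)F (its CF3CO unit is held only in intermediate 6 and leaves again as trifluoroacetate)
Why: Proposed new method: an acid-relayed desilylative aroylation in which the mixed anhydride 6 (closest known reaction type: trifluoroacetic-anhydride-mediated esterification of alcohols and phenols through an acylium-like aroyl transfer) first esterifies the only free hydroxyl, the axial 3-OH, with retention because the C3–O bond is never broken (7); trifluoroacetic acid then C-protonates the phloroglucinol-type ring A at C8, the para-quinoid oxocarbenium puts the charge on O5, trifluoroacetate removes the peri-strained 5-O-silyl group (the same bias as the known trifluoroacetic acid 5-O-desilylation of persilylated flavan-3-ols) and the freed phenol 8 is trapped at once by a second 6, the new aryl ester deactivating ring A so that the 7-O-silyl ether, the less basic ring B and the electron-poor galloyl rings keep their silyl groups.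

**Step 4**
Reactants: 9 7,3',4'-tri-O-TBS-(−)-epicatechin 3,5-bis-O-[3,4,5-tris(TBSO)benzoate]
Product: 10 (−)-epicatechin 3,5-di-O-gallate (2R,3R)
Conditions: HF·pyridine (excess), THF/pyridine, 0 °C → rt
Reagents that add atoms: none
Why: Fluoride-driven global desilylation (Si–F bond formation) under buffered, slightly acidic conditions never generates free phenoxides, so neither the alkyl nor the phenolic gallate ester is cleaved or migrates, and both stereocentres are untouched.

**Compound list**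
1 | gallic acid | OC(=O)c1cc(O)c(O)c(O)c1 | starting material
2 | tert-butyldimethylsilyl 3,4,5-tris(tert-butyldimethylsilyloxy)benzoate | CC(C)(C)[Si](C)(C)OC(=O)c1cc(O[Si](C)(C)C(C)(C)C)c(O[Si](C)(C)C(C)(C)C)c(O[Si](C)(C)C(C)(C)C)c1 | intermediate
3 | 3,4,5-tris(tert-butyldimethylsilyloxy)benzoic acid | OC(=O)c1cc(O[Si](C)(C)C(C)(C)C)c(O[Si](C)(C)C(C)(C)C)c(O[Si](C)(C)C(C)(C)C)c1 | intermediate
4 | (−)-epicatechin, (2R,3R) | Oc1cc(O)cc2c1C[C@@H](O)[C@@H](c1ccc(O)c(O)c1)O2 | starting material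
5 | 5,7,3',4'-tetra-O-TBS-(−)-epicatechin, (2R,3R), 3-OH free | CC(C)(C)[Si](C)(C)Oc1cc(O[Si](C)(C)C(C)(C)C)cc2c1C[C@@H](O)[C@@H](c1ccc(O[Si](C)(C)C(C)(C)C)c(O[Si](C)(C)C(C)(C)C)c1)O2 | intermediate
6 | 3,4,5-tris(TBSO)benzoic trifluoroacetic anhydride | O=C(OC(=O)C(F)(F)F)c1cc(O[Si](C)(C)C(C)(C)C)c(O[Si](C)(C)C(C)(C)C)c(O[Si](C)(C)C(C)(C)C)c1 | intermediate
7 | 5,7,3',4'-tetra-O-TBS-(−)-epicatechin 3-O-[3,4,5-tris(TBSO)benzoate], (2R,3R) | CC(C)(C)[Si](C)(C)Oc1cc(O[Si](C)(C)C(C)(C)C)cc2c1C[C@@H](OC(=O)c1cc(O[Si](C)(C)C(C)(C)C)c(O[Si](C)(C)C(C)(C)C)c(O[Si](C)(C)C(C)(C)C)c1)[C@@H](c1ccc(O[Si](C)(C)C(C)(C)C)c(O[Si](C)(C)C(C)(C)C)c1)O2 | intermediate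
8 | 7,3',4'-tri-O-TBS-(−)-epicatechin 3-O-[3,4,5-tris(TBSO)benzoate], (2R,3R), 5-OH free | Oc1cc(O[Si](C)(C)C(C)(C)C)cc2c1C[C@@H](OC(=O)c1cc(O[Si](C)(C)C(C)(C)C)c(O[Si](C)(C)C(C)(C)C)c(O[Si](C)(C)C(C)(C)C)c1)[C@@H](c1ccc(O[Si](C)(C)C(C)(C)C)c(O[Si](C)(C)C(C)(C)C)c1)O2 | intermediate
9 | 7,3',4'-tri-O-TBS-(−)-epicatechin 3,5-bis-O-[3,4,5-tris(TBSO)benzoate], (2R,3R) | O=C(Oc1cc(O[Si](C)(C)C(C)(C)C)cc2c1C[C@@H](OC(=O)c1cc(O[Si](C)(C)C(C)(C)C)c(O[Si](C)(C)C(C)(C)C)c(O[Si](C)(C)C(C)(C)C)c1)[C@@H](c1ccc(O[Si](C)(C)C(C)(C)C)c(O[Si](C)(C)C(C)(C)C)c1)O2)c1cc(O[Si](C)(C)C(C)(C)C)c(O[Si](C)(C)C(C)(C)C)c(O[Si](C)(C)C(C)(C)C)c1 | intermediate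
10 | (−)-epicatechin 3,5-di-O-gallate, (2R,3R) | O=C(Oc1cc(O)cc2c1C[C@@H](OC(=O)c1cc(O)c(O)c(O)c1)[C@@H](c1ccc(O)c(O)c1)O2)c1cc(O)c(O)c(O)c1 | target

**Totals**
Total step count: 4.
Longest linear sequence: 3 steps (4 → 5 → 9 → 10; the branch 1 → 3 joins at step 3 and is equally long).

**Steps most likely to fail**

Step 3 (the proposed new step). The main risks are Friedel–Crafts C-aroylation of ring A at C6/C8, trifluoroacetylation instead of aroylation at O3, and incomplete or unselective silyl exchange. The fallback uses known chemistry; it sets out from 5 and comes back at 9. Compound 5 is treated with trifluoroacetic acid in CH2Cl2 at 0 °C, the known ring-A-selective 5-O-desilylation of persilylated flavan-3-ols, to give 7,3',4'-tri-O-TBS-(−)-epicatechin F1, which has the 3-OH and 5-OH free. F1 is then esterified twice with acid 3 under Steglich conditions (EDC·HCl, DMAP, CH2Cl2, rt) to give 9.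

Step 2. The risk is over-silylation at O3 or incomplete phenol silylation, giving mixtures. The fallback sets out from 4 and comes back at 5. Exhaustive silylation (TBSOTf, 2,6-lutidine, CH2Cl2, 0 °C → rt) gives 3,5,7,3',4'-penta-O-TBS-(−)-epicatechin F2 with no selectivity requirement. The single alkyl silyl ether at O3 is then removed by mild acid methanolysis (cat. camphorsulfonic acid, MeOH/CH2Cl2, 0 °C), which spares aryl silyl ethers, to give 5.

Step 4. The risk is a sluggish ninefold desilylation with partial loss or migration of the phenolic 5-O-gallate. The fallback sets out from 5 and comes back at 10; it moves six of the nine protecting groups to benzyl ethers so that the last step is a neutral hydrogenolysis. Compound 5 is converted into 7,3',4'-tri-O-TBS-(−)-epicatechin F1 as in the first fallback. F1 is acylated with commercial 3,4,5-tris(benzyloxy)benzoyl chloride F3 (Et3N, DMAP, CH2Cl2) to give 7,3',4'-tri-O-TBS-(−)-epicatechin 3,5-bis-O-[3,4,5-tris(benzyloxy)benzoate] F4. Only three aryl silyl ethers then need HF·pyridine, giving (−)-epicatechin 3,5-bis-O-[3,4,5-tris(benzyloxy)benzoate] F5. Hydrogenolysis (H2, Pd(OH)2/C, THF/EtOAc, rt) removes the six benzyl groups and gives 10.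

**Further compounds**
F1 | step 3 | 7,3',4'-tri-O-TBS-(−)-epicatechin, (2R,3R), 3-OH and 5-OH free | Oc1cc(O[Si](C)(C)C(C)(C)C)cc2c1C[C@@H](O)[C@@H](c1ccc(O[Si](C)(C)C(C)(C)C)c(O[Si](C)(C)C(C)(C)C)c1)O2
F2 | step 2 | 3,5,7,3',4'-penta-O-TBS-(−)-epicatechin, (2R,3R) | CC(C)(C)[Si](C)(C)Oc1cc(O[Si](C)(C)C(C)(C)C)cc2c1C[C@@H](O[Si](C)(C)C(C)(C)C)[C@@H](c1ccc(O[Si](C)(C)C(C)(C)C)c(O[Si](C)(C)C(C)(C)C)c1)O2
F3 | step 4 | 3,4,5-tris(benzyloxy)benzoyl chloride | ClC(=O)c1cc(OCc2ccccc2)c(OCc2ccccc2)c(OCc2ccccc2)c1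
F4 | step 4 | 7,3',4'-tri-O-TBS-(−)-epicatechin 3,5-bis-O-[3,4,5-tris(benzyloxy)benzoate], (2R,3R) | O=C(Oc1cc(O[Si](C)(C)C(C)(C)C)cc2c1C[C@@H](OC(=O)c1cc(OCc3ccccc3)c(OCc3ccccc3)c(OCc3ccccc3)c1)[C@@H](c1ccc(O[Si](C)(C)C(C)(C)C)c(O[Si](C)(C)C(C)(C)C)c1)O2)c1cc(OCc2ccccc2)c(OCc2ccccc2)c(OCc2ccccc2)c1
F5 | step 4 | (−)-epicatechin 3,5-bis-O-[3,4,5-tris(benzyloxy)benzoate], (2R,3R) | O=C(Oc1cc(O)cc2c1C[C@@H](OC(=O)c1cc(OCc3ccccc3)c(OCc3ccccc3)c(OCc3ccccc3)c1)[C@@H](c1ccc(O)c(O)c1)O2)c1cc(OCc2ccccc2)c(OCc2ccccc2)c(OCc2ccccc2)c1
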